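**Conventions.** Benzofuran numbering is used for the target (O1, C2, C3, C3a, C4–C7, C7a). Ring A is the benzene ring of the benzofuran, ring B the dihydrofuran ring, ring C the 4-hydroxy-3,5-dimethoxyphenyl (syringyl) ring.

## Analysis of the target

The target is a 2-aryl-2,3-dihydrobenzofuran neolignan in which ring A is fused to ring B, with ring C on C2 and a hydroxymethyl group on C3. Ring A carries O1 on C7a, a methoxyl on C7, an (E)-acrylic acid on C5, and hydrogens on C4 and C6. The two contiguous stereocentres are C2 (S) and C3 (R), with ring C and the hydroxymethyl group trans on ring B. Because trans is also the more stable arrangement, the real stereochemical task is absolute configuration. The sensitive groups are the free phenol para to C2 (it lets the benzylic C2–O1 bond open to a quinone methide in strong acid or hot base), the acrylic acid and the primary alcohol. The difficulty is to combine reliable control of C2/C3 with the crowded substitution pattern of ring A, where two adjacent oxygens sit meta to the side chain. The strategy rests on reading ring A as four pieces: C7 with its methoxyl as a methoxycarbene carbon, C6 and C5 as a terminal alkyne, C4 as a carbonyl ligand, and C3a=C7a as the enol-ether double bond of a dihydrofuran. That dihydrofuran already contains O1, C2 with ring C, and C3 with its protected hydroxymethyl group.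

## Retrosynthetic reasoning

**26 to 25.** The C=C bond of the acrylic acid is cut, leaving aldehyde 25. It is made last by a decarboxylative Knoevenagel–Doebner condensation, because an acrylate would not survive the organolithium, carbene and palladium hydride chemistry used earlier. The condensation must deliver only the E-alkene, which the decarboxylative pathway does.

**25 to 22 (through 24 and 23).** These are changes of functional group only. One acid treatment of 24 frees the aldehyde from its diethyl acetal, the ring C phenol from its methoxymethyl ether and the alcohol from its silyl ether. The benzannulation unavoidably puts a hydroxyl on C4, so 24 is traced to triflate 23 and phenol 22; the C4–O bond is replaced by C4–H through palladium-catalysed hydride transfer. This is the price of the ring construction and costs two steps.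

**22 to 19 and 20 (key disconnection).** Three bonds of ring A are cut: C7–C6, C5–C4 and C4–C3a. This leaves carbene complex 19, alkyne 20 and one carbonyl ligand. The cut is made here because the steric bias of a terminal alkyne fixes the whole substitution pattern of ring A in one operation. The O1–C7a bond and both stereocentres are already in place and are not touched. The forward reaction has to insert the alkyne with the acetal carbon distal to the carbene carbon and close the ring onto C3a.

**19 to 15 and 16.** The bond between the carbene carbon (future C7) and C7a is cut. Forward, 15 is metallated at its enol-ether C–H, the vinyl anion adds to a carbonyl ligand of 16, and the acylmetalate is O-methylated. This places the future C7 methoxyl directly.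

**15 to 10 (through 13).** The enol-ether double bond (future C3a=C7a) is traced to lactol 13 by dehydration. The lactol is traced to alkene 10 by oxidative removal of the terminal alkene carbon. The aldehyde so formed is captured by the benzylic hydroxyl, which becomes O1. The allyl group of 10 therefore supplies C3a and C7a.

**10 to 5 and 2 (through 9 and 8).** The C2–C3 bond is cut as an aldol bond between imide 5 and aldehyde 2. This is the only step that creates stereocentres, and the oxazolidinone controls both. The syn-aldol relationship in 8 becomes the trans relationship on ring B, because the ring is later closed through the allyl-derived carbon and the carbinol oxygen. Reduction (9) and selective silylation (10) turn the imide carbonyl into the protected C3 hydroxymethyl group.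

**5 to 3 and 4; 2 to 1.** The imide comes from N-acylation of auxiliary 3 with acid chloride 4. Aldehyde 2 comes from protection of syringaldehyde 1.

## Alternatives that were turned down

**Alternative 1: ring contraction of a flavanone by oxidative 1,2-aryl shift.**
- Disconnection: C3–C3a, with ring B arising from the pyranone ring of flavanone A2.
- Forward key step: A2 is treated with PhI(OAc)2, HC(OMe)3 and H2SO4 in methanol. The enol ether is attacked by iodine at C3, the ring A carbon migrates from the ketal carbon to C3 as iodobenzene leaves, and the former carbonyl carbon ends as the methyl ester of A1.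
- For: ring A is bought with its bromine and methoxyl in place, the trans geometry follows from migration anti to the departing iodine, and the bromide can take the acrylate by a Heck coupling without any deoxygenation. On construction of ring A this alternative is stronger than the chosen route.
- Against: the absolute configuration rests on an enantioenriched flavanone whose C2 centre is labile through reversible oxa-Michael opening to the chalcone, and the key step uses strong acid. Ring C must be deactivated as a mesylate to survive the oxidant. Removal of that mesylate needs base or a nucleophile, while C3 carries an ester with an acidic hydrogen and a β-aryloxy leaving group, so epimerization and ring opening threaten. The ester must be reduced before the acrylate is installed.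
- Comparison: shorter on ring A, weaker on stereochemical security. The chosen route offers stereocentres set by an auxiliary-controlled aldol, and a C3 substituent that is never at the ester oxidation level once ring B exists.

**Alternative 2: three-component conjunctive coupling.**
- Disconnection: C2–ring C and C3–C3a across an alkene.
- Forward key step: alkenyl boronate A4 and aryllithium A6 form a boron ate complex. With aryl iodide A5, Pd(OAc)2 and a chiral diphosphine ligand, ring C migrates from boron to the adjacent carbon while the arylpalladium species delivers ring A to the other alkene carbon, giving A3.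
- For: high convergence, catalytic control of both stereocentres in one step, and a step count to the target that should be lower than that of the chosen route. On step economy and atom economy it is stronger.
- Against: a 1,2-disubstituted alkenyl boronate is a much poorer migrating terminus than a vinyl boronate. The electrophile is an electron-rich iodide with an ortho benzyloxy group, and halide is known to interfere with ate-complex chemistry. The benzylic boronate next to a trioxygenated ring is prone to protodeboronation. Since the boron in A3 occupies the position of O1, ring closure after oxidation must occur with net retention at C2, that is, through an ionized benzylic centre, so the stereochemical information at C2 is not used directly. Two benzyl ethers must also be removed.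
- Comparison: the chosen route is longer, but every step has direct precedent on its substrate class and the C2–O1 bond is formed once, in the aldol, and never substituted afterwards.

**Alternative 3: formal [4+1] annulation of a nitrostyrene with a sulfonium benzylide.**
- Disconnection: C2–C3 and O1–C2.
- Forward key step: the ylide from sulfonium salt A9 (made from one enantiomer of a C2-symmetric thiolane; the sense would be chosen to fit) adds to the β-carbon of nitroalkene A8, and the phenoxide then displaces the sulfide at C2, closing ring B to A7.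
- For: both partners are one or two steps from commercial aldehydes, ring B and both stereocentres arise in one step, and the bromide is ready for a Heck coupling. It reaches the bicyclic core faster than the chosen route.
- Against: the enantioselectivity depends on a stoichiometric chiral sulfide in a conjugate addition, where facial control is less predictable than in an auxiliary aldol. The displacement at a benzylic sulfonium carbon bearing an electron-rich ring can drift towards ionization. The nitromethyl group must become hydroxymethyl through a Nef reaction, which passes through a C3 aldehyde whose enol can expel O1 or epimerize C3.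
- Comparison: shorter, but weaker in stereochemical security and in the C3 side chain. The chosen route carries the C3 substituent as a silyl ether from the aldol onwards.

Key step: step 9

Assumption: lactol 13 and the species 11, 12 and 14 around it are handled as mixtures at the one carbon that is not a target stereocentre, since that centre is destroyed in step 7.

## Route

Step 1
Reactants: 1 syringaldehyde (4-hydroxy-3,5-dimethoxybenzaldehyde)
Product: 2 3,5-dimethoxy-4-(methoxymethoxy)benzaldehyde
Conditions: MOMCl, i-Pr2NEt, CH2Cl2, 0 °C to rt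
Reagents that add atoms: chloromethyl methyl ether, COCCl
Why: O-alkylation of the acidic para-formyl phenol (methoxymethyl protection); the acetal ether tolerates the boron, hydride and organolithium steps and falls off in the acid step 12.

Step 2
Reactants: 3 (4S)-4-benzyl-1,3-oxazolidin-2-one; 4 pent-4-enoyl chloride
Product: 5 (4S)-4-benzyl-3-(pent-4-enoyl)-1,3-oxazolidin-2-one
Conditions: Et3N, DMAP (cat.), CH2Cl2, 0 °C to rt
Reagents that add atoms: none
Why: DMAP-catalysed N-acylation of the oxazolidinone by the acid chloride; no stereocentre is involved.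

Step 3
Reactants: 5 (4S)-4-benzyl-3-(pent-4-enoyl)-1,3-oxazolidin-2-one; 2 3,5-dimethoxy-4-(methoxymethoxy)benzaldehyde
Product: 8 (4S)-4-benzyl-3-[(2S)-2-{(S)-[3,5-dimethoxy-4-(methoxymethoxy)phenyl](hydroxy)methyl}pent-4-enoyl]-1,3-oxazolidin-2-one, via dibutylboron Z-enolate 6 (not isolated), via dibutylboron aldolate 7 (not isolated)
Conditions: Bu2BOTf, i-Pr2NEt, CH2Cl2, 0 °C; 2, −78 to 0 °C; then pH 7 buffer, MeOH, H2O2, 0 °C
Reagents that add atoms: none
Why: Evans syn-aldol reaction; the Z-boron enolate adds through a chair Zimmerman–Traxler transition state on the enolate face opposite the benzyl group of the (S)-auxiliary. This sets the carbinol carbon (future C2, S) and the α-carbon (future C3) together as the syn pair, which becomes trans on ring B; peroxide then cleaves the boron aldolate.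

Step 4
Reactants: 8 (4S)-4-benzyl-3-[(2S)-2-{(S)-[3,5-dimethoxy-4-(methoxymethoxy)phenyl](hydroxy)methyl}pent-4-enoyl]-1,3-oxazolidin-2-one
Product: 9 (1S,2R)-1-[3,5-dimethoxy-4-(methoxymethoxy)phenyl]-2-(prop-2-en-1-yl)propane-1,3-diol
Conditions: LiBH4, THF, 0 °C to rt
Reagents that add atoms: none
Why: Reductive cleavage of the N-acyloxazolidinone to the primary alcohol with release of the auxiliary; hydride attack on the imide carbonyl is faster than retro-aldol at this temperature, so both stereocentres are kept.

Step 5
Reactants: 9 (1S,2R)-1-[3,5-dimethoxy-4-(methoxymethoxy)phenyl]-2-(prop-2-en-1-yl)propane-1,3-diol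
Product: 10 (1S,2R)-2-({[tert-butyl(dimethyl)silyl]oxy}methyl)-1-[3,5-dimethoxy-4-(methoxymethoxy)phenyl]pent-4-en-1-ol
Conditions: TBSCl, imidazole, CH2Cl2, 0 °C
Reagents that add atoms: tert-butyldimethylsilyl chloride, CC(C)(C)[Si](C)(C)Cl
Why: Selective silylation of the primary hydroxyl over the hindered secondary benzylic hydroxyl, which must stay free to become O1.

Step 6
Reactants: 10 (1S,2R)-2-({[tert-butyl(dimethyl)silyl]oxy}methyl)-1-[3,5-dimethoxy-4-(methoxymethoxy)phenyl]pent-4-en-1-ol
Product: 13 (4R,5S)-4-({[tert-butyl(dimethyl)silyl]oxy}methyl)-5-[3,5-dimethoxy-4-(methoxymethoxy)phenyl]oxolan-2-ol (anomers), via triol 11 (not isolated), via hydroxy aldehyde 12 (not isolated)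
Conditions: OsO4 (cat.), NaIO4, 2,6-lutidine, dioxane–H2O, rt
Reagents that add atoms: osmium tetroxide (catalytic oxygen carrier), O=[Os](=O)(=O)=O; NaIO4 (terminal oxidant), [Na+].[O-]I(=O)(=O)=O
Why: Lemieux–Johnson cleavage of the terminal alkene removes one carbon, and the γ-hydroxy aldehyde closes at once to the five-membered lactol. This oxidant leaves the electron-rich ring C alone, which ozone might not.

Step 7
Reactants: 13 (4R,5S)-4-({[tert-butyl(dimethyl)silyl]oxy}methyl)-5-[3,5-dimethoxy-4-(methoxymethoxy)phenyl]oxolan-2-ol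
Product: 15 tert-butyl({(2S,3R)-2-[3,5-dimethoxy-4-(methoxymethoxy)phenyl]-2,3-dihydrofuran-3-yl}methoxy)dimethylsilane, via anomeric mesylate 14 (not isolated)
Conditions: MsCl, Et3N (excess), CH2Cl2, −40 °C to reflux
Reagents that add atoms: none
Why: Dehydration of a lactol to a cyclic enol ether through its anomeric mesylate, as in furanoid glycal synthesis. Only the ring CH2 carries a β-hydrogen, so one regioisomer can form, and the basic medium protects the enol ether and the acetal ether.

Step 8
Reactants: 15 tert-butyl({(2S,3R)-2-[3,5-dimethoxy-4-(methoxymethoxy)phenyl]-2,3-dihydrofuran-3-yl}methoxy)dimethylsilane; 16 chromium hexacarbonyl, Cr(CO)6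
Product: 19 pentacarbonyl{[(4R,5S)-4-({[tert-butyl(dimethyl)silyl]oxy}methyl)-5-[3,5-dimethoxy-4-(methoxymethoxy)phenyl]-4,5-dihydrofuran-2-yl](methoxy)methylidene}chromium, via vinyllithium 17 (not isolated), via lithium acylchromate 18 (not isolated)
Conditions: t-BuLi, THF, −78 to −20 °C; Cr(CO)6, −78 °C to rt; then Me3OBF4, CH2Cl2, 0 °C
Reagents that add atoms: trimethyloxonium tetrafluoroborate, C[O+](C)C.F[B-](F)(F)F
Why: Fischer carbene synthesis; the vinylic C–H next to the ring oxygen is the kinetically most acidic site, as in C1 lithiation of glycals. The vinyllithium adds to a carbonyl ligand, and the acylchromate is O-methylated by the Meerwein salt; the stereocentres are not involved.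

Step 9
Reactants: 19 pentacarbonyl{[(4R,5S)-4-({[tert-butyl(dimethyl)silyl]oxy}methyl)-5-[3,5-dimethoxy-4-(methoxymethoxy)phenyl]-4,5-dihydrofuran-2-yl](methoxy)methylidene}chromium; 20 3,3-diethoxyprop-1-yne
Product: 22 (2S,3R)-3-({[tert-butyl(dimethyl)silyl]oxy}methyl)-5-(diethoxymethyl)-2-[3,5-dimethoxy-4-(methoxymethoxy)phenyl]-7-methoxy-2,3-dihydro-1-benzofuran-4-ol, via tricarbonylchromium arene complex 21 (not isolated)
Conditions: 20 (2 equiv), THF, 50 °C, Ar; then air, Et2O, rt; Et3N-buffered SiO2
Reagents that add atoms: none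
Why: Dötz benzannulation of an alkenyl(methoxy)carbene complex of zerovalent chromium with a terminal alkyne; the closest known case is the benzannulation of carbene complexes made from lithiated cyclic enol ethers. Thermal loss of one carbonyl ligand opens a site for 20, which inserts into the Cr=C bond (forming C7–C6) to give a vinylcarbene, and CO insertion (forming C5–C4) then gives a chromium-bound dienylketene. Ring A is closed by 6π-electrocyclization of this ketene onto C3a (forming C4–C3a); the cyclohexadienone tautomerizes to the phenol by shift of the C3a hydrogen, and the arene arises as its Cr(CO)3 complex 21, which air demetallates. No stereocentre is created; C2 and C3 are spectators because the medium is neutral and the C3 hydrogen never belongs to an enolizable system. The selectivity needed is regiochemical: the alkyne inserts with its bulkier acetal-bearing carbon away from the carbene substituents, which puts CH(OEt)2 on C5 next to the CO-derived C4 and hydrogen on C6 next to the methoxylated C7, and a terminal alkyne gives the largest such bias. Phenol formation is favoured over cyclopentannulation or cyclobutenone formation by the alkenyl (not aryl) carbene and the coordinating solvent, and O1 is part of the enol ether and has no way to leave.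

Step 10
Reactants: 22 (2S,3R)-3-({[tert-butyl(dimethyl)silyl]oxy}methyl)-5-(diethoxymethyl)-2-[3,5-dimethoxy-4-(methoxymethoxy)phenyl]-7-methoxy-2,3-dihydro-1-benzofuran-4-ol
Product: 23 (2S,3R)-3-({[tert-butyl(dimethyl)silyl]oxy}methyl)-5-(diethoxymethyl)-2-[3,5-dimethoxy-4-(methoxymethoxy)phenyl]-7-methoxy-2,3-dihydro-1-benzofuran-4-yl trifluoromethanesulfonate
Conditions: PhNTf2, Cs2CO3, DMF, rt
Reagents that add atoms: N-phenylbis(trifluoromethanesulfonimide), O=S(=O)(N(c1ccccc1)S(=O)(=O)C(F)(F)F)C(F)(F)F
Why: O-sulfonylation of the hindered phenoxide with a neutral triflyl donor; no Lewis or Brønsted acid is present that could open the ortho acetal or the methoxymethyl ether.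

Step 11
Reactants: 23 (2S,3R)-3-({[tert-butyl(dimethyl)silyl]oxy}methyl)-5-(diethoxymethyl)-2-[3,5-dimethoxy-4-(methoxymethoxy)phenyl]-7-methoxy-2,3-dihydro-1-benzofuran-4-yl trifluoromethanesulfonate
Product: 24 tert-butyl({(2S,3R)-5-(diethoxymethyl)-2-[3,5-dimethoxy-4-(methoxymethoxy)phenyl]-7-methoxy-2,3-dihydro-1-benzofuran-3-yl}methoxy)dimethylsilane
Conditions: Pd(OAc)2 (cat.), dppp, HCO2H, Et3N (excess), DMF, 80 °C
Reagents that add atoms: none
Why: Palladium-catalysed formate reduction of an aryl triflate; zerovalent palladium formed in the flask adds oxidatively to C4–O, formate exchanges for triflate and loses CO2, and reductive elimination gives C4–H. Excess amine keeps the acetal intact.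

Step 12
Reactants: 24 tert-butyl({(2S,3R)-5-(diethoxymethyl)-2-[3,5-dimethoxy-4-(methoxymethoxy)phenyl]-7-methoxy-2,3-dihydro-1-benzofuran-3-yl}methoxy)dimethylsilane
Product: 25 (2S,3R)-2-(4-hydroxy-3,5-dimethoxyphenyl)-3-(hydroxymethyl)-7-methoxy-2,3-dihydro-1-benzofuran-5-carbaldehyde
Conditions: 2 M aq. HCl, THF, 40 °C
Reagents that add atoms: water, O
Why: Acid hydrolysis of three acid-labile groups at once (diethyl acetal, aryl methoxymethyl ether, primary silyl ether). Any reversible ionization at C2 should return the trans ring, because C3 is untouched and trans is the stable arrangement.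

Step 13
Reactants: 25 (2S,3R)-2-(4-hydroxy-3,5-dimethoxyphenyl)-3-(hydroxymethyl)-7-methoxy-2,3-dihydro-1-benzofuran-5-carbaldehyde
Product: 26 (2E)-3-[(2S,3R)-2-(4-hydroxy-3,5-dimethoxyphenyl)-3-(hydroxymethyl)-7-methoxy-2,3-dihydro-1-benzofuran-5-yl]prop-2-enoic acid
Conditions: malonic acid, pyridine, piperidine (cat.), 80 °C; then aq. HCl
Reagents that add atoms: malonic acid, OC(=O)CC(=O)O
Why: Knoevenagel–Doebner condensation; amine-catalysed condensation followed by decarboxylation in pyridine should give the E-acrylic acid, and free phenols and alcohols are tolerated as in the classical preparation of hydroxycinnamic acids.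

## Compound list

1 | syringaldehyde (4-hydroxy-3,5-dimethoxybenzaldehyde) | COc1cc(C=O)cc(OC)c1O | starting material
2 | 3,5-dimethoxy-4-(methoxymethoxy)benzaldehyde | COCOc1c(OC)cc(C=O)cc1OC | intermediate
3 | (4S)-4-benzyl-1,3-oxazolidin-2-one | O=C1N[C@@H](Cc2ccccc2)CO1 | starting material
4 | pent-4-enoyl chloride | C=CCCC(Cl)=O | starting material
5 | (4S)-4-benzyl-3-(pent-4-enoyl)-1,3-oxazolidin-2-one | C=CCCC(=O)N1[C@@H](Cc2ccccc2)COC1=O | intermediate
6 | dibutylboron Z-enolate of 5 (not isolated) | CCCCB(CCCC)O/C(=C\CC=C)N1[C@@H](Cc2ccccc2)COC1=O | intermediate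
7 | dibutylboron aldolate of 8 (not isolated) | C=CC[C@@H]([C@H](OB(CCCC)CCCC)c1cc(OC)c(OCOC)c(OC)c1)C(=O)N1[C@@H](Cc2ccccc2)COC1=O | intermediate
8 | (4S)-4-benzyl-3-[(2S)-2-{(S)-[3,5-dimethoxy-4-(methoxymethoxy)phenyl](hydroxy)methyl}pent-4-enoyl]-1,3-oxazolidin-2-one | C=CC[C@@H]([C@H](O)c1cc(OC)c(OCOC)c(OC)c1)C(=O)N1[C@@H](Cc2ccccc2)COC1=O | intermediate
9 | (1S,2R)-1-[3,5-dimethoxy-4-(methoxymethoxy)phenyl]-2-(prop-2-en-1-yl)propane-1,3-diol | C=CC[C@@H]([C@H](O)c1cc(OC)c(OCOC)c(OC)c1)CO | intermediate
10 | (1S,2R)-2-({[tert-butyl(dimethyl)silyl]oxy}methyl)-1-[3,5-dimethoxy-4-(methoxymethoxy)phenyl]pent-4-en-1-ol | C=CC[C@@H]([C@H](O)c1cc(OC)c(OCOC)c(OC)c1)CO[Si](C)(C)C(C)(C)C | intermediate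
11 | (1S,2R)-2-({[tert-butyl(dimethyl)silyl]oxy}methyl)-1-[3,5-dimethoxy-4-(methoxymethoxy)phenyl]pentane-1,4,5-triol, C4 epimers (not isolated) | OCC(O)C[C@@H]([C@H](O)c1cc(OC)c(OCOC)c(OC)c1)CO[Si](C)(C)C(C)(C)C | intermediate
12 | (3R,4S)-3-({[tert-butyl(dimethyl)silyl]oxy}methyl)-4-[3,5-dimethoxy-4-(methoxymethoxy)phenyl]-4-hydroxybutanal (not isolated) | O=CC[C@@H]([C@H](O)c1cc(OC)c(OCOC)c(OC)c1)CO[Si](C)(C)C(C)(C)C | intermediate
13 | (4R,5S)-4-({[tert-butyl(dimethyl)silyl]oxy}methyl)-5-[3,5-dimethoxy-4-(methoxymethoxy)phenyl]oxolan-2-ol, anomers | OC1C[C@H](CO[Si](C)(C)C(C)(C)C)[C@@H](c2cc(OC)c(OCOC)c(OC)c2)O1 | intermediate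
14 | (4R,5S)-4-({[tert-butyl(dimethyl)silyl]oxy}methyl)-5-[3,5-dimethoxy-4-(methoxymethoxy)phenyl]oxolan-2-yl methanesulfonate (not isolated) | CS(=O)(=O)OC1C[C@H](CO[Si](C)(C)C(C)(C)C)[C@@H](c2cc(OC)c(OCOC)c(OC)c2)O1 | intermediate
15 | tert-butyl({(2S,3R)-2-[3,5-dimethoxy-4-(methoxymethoxy)phenyl]-2,3-dihydrofuran-3-yl}methoxy)dimethylsilane | C1=C[C@H](CO[Si](C)(C)C(C)(C)C)[C@@H](c2cc(OC)c(OCOC)c(OC)c2)O1 | intermediate
16 | chromium hexacarbonyl, Cr(CO)6 | O=C=[Cr](=C=O)(=C=O)(=C=O)(=C=O)=C=O | starting material
17 | [(4R,5S)-4-({[tert-butyl(dimethyl)silyl]oxy}methyl)-5-[3,5-dimethoxy-4-(methoxymethoxy)phenyl]-4,5-dihydrofuran-2-yl]lithium (not isolated) | [Li]C1=C[C@H](CO[Si](C)(C)C(C)(C)C)[C@@H](c2cc(OC)c(OCOC)c(OC)c2)O1 | intermediate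
18 | lithium pentacarbonyl[(4R,5S)-4-({[tert-butyl(dimethyl)silyl]oxy}methyl)-5-[3,5-dimethoxy-4-(methoxymethoxy)phenyl]-4,5-dihydrofuran-2-carbonyl]chromate (not isolated) | [Li+].[O-]C(C1=C[C@H](CO[Si](C)(C)C(C)(C)C)[C@@H](c2cc(OC)c(OCOC)c(OC)c2)O1)=[Cr](=C=O)(=C=O)(=C=O)(=C=O)=C=O | intermediate
19 | pentacarbonyl{[(4R,5S)-4-({[tert-butyl(dimethyl)silyl]oxy}methyl)-5-[3,5-dimethoxy-4-(methoxymethoxy)phenyl]-4,5-dihydrofuran-2-yl](methoxy)methylidene}chromium | COc1cc([C@H]2OC(C(OC)=[Cr](=C=O)(=C=O)(=C=O)(=C=O)=C=O)=C[C@@H]2CO[Si](C)(C)C(C)(C)C)cc(OC)c1OCOC | intermediate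
20 | 3,3-diethoxyprop-1-yne | C#CC(OCC)OCC | starting material
21 | tricarbonyl(η6-arene)chromium complex of 22, Cr(CO)3 on ring A (not isolated) | COc1cc([C@H]2Oc3c(OC)cc(C(OCC)OCC)c(O)c3[C@@H]2CO[Si](C)(C)C(C)(C)C)cc(OC)c1OCOC.O=C=[Cr](=C=O)=C=O | intermediate
22 | (2S,3R)-3-({[tert-butyl(dimethyl)silyl]oxy}methyl)-5-(diethoxymethyl)-2-[3,5-dimethoxy-4-(methoxymethoxy)phenyl]-7-methoxy-2,3-dihydro-1-benzofuran-4-ol | COc1cc([C@H]2Oc3c(OC)cc(C(OCC)OCC)c(O)c3[C@@H]2CO[Si](C)(C)C(C)(C)C)cc(OC)c1OCOC | intermediate
23 | (2S,3R)-3-({[tert-butyl(dimethyl)silyl]oxy}methyl)-5-(diethoxymethyl)-2-[3,5-dimethoxy-4-(methoxymethoxy)phenyl]-7-methoxy-2,3-dihydro-1-benzofuran-4-yl trifluoromethanesulfonate | COc1cc([C@H]2Oc3c(OC)cc(C(OCC)OCC)c(OS(=O)(=O)C(F)(F)F)c3[C@@H]2CO[Si](C)(C)C(C)(C)C)cc(OC)c1OCOC | intermediate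
24 | tert-butyl({(2S,3R)-5-(diethoxymethyl)-2-[3,5-dimethoxy-4-(methoxymethoxy)phenyl]-7-methoxy-2,3-dihydro-1-benzofuran-3-yl}methoxy)dimethylsilane | COc1cc([C@H]2Oc3c(OC)cc(C(OCC)OCC)cc3[C@@H]2CO[Si](C)(C)C(C)(C)C)cc(OC)c1OCOC | intermediate
25 | (2S,3R)-2-(4-hydroxy-3,5-dimethoxyphenyl)-3-(hydroxymethyl)-7-methoxy-2,3-dihydro-1-benzofuran-5-carbaldehyde | COc1cc([C@H]2Oc3c(OC)cc(C=O)cc3[C@@H]2CO)cc(OC)c1O | intermediate
26 | (2E)-3-[(2S,3R)-2-(4-hydroxy-3,5-dimethoxyphenyl)-3-(hydroxymethyl)-7-methoxy-2,3-dihydro-1-benzofuran-5-yl]prop-2-enoic acid | COc1cc([C@H]2Oc3c(OC)cc(/C=C/C(=O)O)cc3[C@@H]2CO)cc(OC)c1O | target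

## Step count and risks

Total step count: 13. Longest linear sequence: 12 steps (from 1 through steps 1 and 3–13; the branch 3 + 4 to 5 adds step 2).

**Step 9 (key step).** Two processes are the most likely to go wrong. The first is ionization of the benzylic acetal in the chromium-bound ortho-hydroxyaryl product, where loss of ethoxide is helped by the Cr(CO)3 group and the neighbouring phenol. The second is diversion of the vinylcarbene or vinylketene into cyclobutenone formation or uptake of a second alkyne. The fallback moves the C5 carbon to the benzylic ether oxidation level, which cannot ionize in that way. It sets out from 19, which would be heated with triethyl(prop-2-yn-1-yloxy)silane in THF to give the tricarbonylchromium arene complex F1 and, after air, the phenol F2. PhNTf2 and Cs2CO3 would give the triflate F3, and Pd(OAc)2, dppp, HCO2H and Et3N the deoxygenated arene F4. PPTS in methanol at 0 °C should remove only the triethylsilyl ether, giving the benzylic alcohol F5. MnO2 in CH2Cl2 would give the protected aldehyde F6, and aqueous HCl in THF would bring the sequence back to 25.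

**Step 8.** Deprotonation may not be confined to the vinylic position: the benzylic C2–H (also next to oxygen) and the ring C positions ortho to methoxyl can compete, leading to rearrangement or wrong carbene complexes. The fallback generates the same vinyllithium by tin–lithium exchange and also bypasses the dehydration of step 7. It sets out from 13, which with PhSO2H and CaCl2 in CH2Cl2 would give the anomeric sulfone F7. Deprotonation next to sulfur (n-BuLi, THF, −78 °C) and quenching with Bu3SnCl would give the geminal stannyl sulfone F8, which should lose sulfinate on warming with i-Pr2NEt to give the vinylstannane F9. Treatment of F9 with n-BuLi at −78 °C regenerates 17, which is carried on with Cr(CO)6 and Me3OBF4 as in step 8 to rejoin the route at 19.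

**Step 11.** Oxidative addition into a triflate flanked by two ortho substituents on an electron-rich ring may be slow, so that S–O cleavage back to the phenol takes over. The fallback activates the triflate with an ortho formyl group before reduction. It sets out from 23, which with aqueous HCl in THF would give the unprotected formyl triflate F10; Pd(OAc)2, dppp, HCO2H and Et3N in DMF would then reduce it and rejoin the route at 25.

**Step 13.** With the ring C phenol free, hot amine base may open ring B through the para-phenoxide (quinone methide formation at C2), or piperidine may add to the intermediates. The fallback avoids amine base. It sets out from 25, which with Ph3P=CHCO2t-Bu in toluene at 60 °C would give the tert-butyl ester F11; trifluoroacetic acid in CH2Cl2 at 0 °C, followed by a mild bicarbonate wash to remove any trifluoroacetate ester, would give 26.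

## Further compounds

F1 | step 9 | tricarbonyl(η6-arene)chromium complex of F2, Cr(CO)3 on ring A (not isolated) | COc1cc([C@H]2Oc3c(OC)cc(CO[Si](CC)(CC)CC)c(O)c3[C@@H]2CO[Si](C)(C)C(C)(C)C)cc(OC)c1OCOC.O=C=[Cr](=C=O)=C=O
F2 | step 9 | (2S,3R)-3-({[tert-butyl(dimethyl)silyl]oxy}methyl)-2-[3,5-dimethoxy-4-(methoxymethoxy)phenyl]-7-methoxy-5-{[(triethylsilyl)oxy]methyl}-2,3-dihydro-1-benzofuran-4-ol | COc1cc([C@H]2Oc3c(OC)cc(CO[Si](CC)(CC)CC)c(O)c3[C@@H]2CO[Si](C)(C)C(C)(C)C)cc(OC)c1OCOC
F3 | step 9 | (2S,3R)-3-({[tert-butyl(dimethyl)silyl]oxy}methyl)-2-[3,5-dimethoxy-4-(methoxymethoxy)phenyl]-7-methoxy-5-{[(triethylsilyl)oxy]methyl}-2,3-dihydro-1-benzofuran-4-yl trifluoromethanesulfonate | COc1cc([C@H]2Oc3c(OC)cc(CO[Si](CC)(CC)CC)c(OS(=O)(=O)C(F)(F)F)c3[C@@H]2CO[Si](C)(C)C(C)(C)C)cc(OC)c1OCOC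
F4 | step 9 | tert-butyl({(2S,3R)-2-[3,5-dimethoxy-4-(methoxymethoxy)phenyl]-7-methoxy-5-{[(triethylsilyl)oxy]methyl}-2,3-dihydro-1-benzofuran-3-yl}methoxy)dimethylsilane | COc1cc([C@H]2Oc3c(OC)cc(CO[Si](CC)(CC)CC)cc3[C@@H]2CO[Si](C)(C)C(C)(C)C)cc(OC)c1OCOC
F5 | step 9 | {(2S,3R)-3-({[tert-butyl(dimethyl)silyl]oxy}methyl)-2-[3,5-dimethoxy-4-(methoxymethoxy)phenyl]-7-methoxy-2,3-dihydro-1-benzofuran-5-yl}methanol | COc1cc([C@H]2Oc3c(OC)cc(CO)cc3[C@@H]2CO[Si](C)(C)C(C)(C)C)cc(OC)c1OCOC
F6 | step 9 | (2S,3R)-3-({[tert-butyl(dimethyl)silyl]oxy}methyl)-2-[3,5-dimethoxy-4-(methoxymethoxy)phenyl]-7-methoxy-2,3-dihydro-1-benzofuran-5-carbaldehyde | COc1cc([C@H]2Oc3c(OC)cc(C=O)cc3[C@@H]2CO[Si](C)(C)C(C)(C)C)cc(OC)c1OCOC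
F7 | step 8 | tert-butyl({(2S,3R)-5-(benzenesulfonyl)-2-[3,5-dimethoxy-4-(methoxymethoxy)phenyl]oxolan-3-yl}methoxy)dimethylsilane, C5 epimers | O=S(=O)(c1ccccc1)C1C[C@H](CO[Si](C)(C)C(C)(C)C)[C@@H](c2cc(OC)c(OCOC)c(OC)c2)O1
F8 | step 8 | tributyl{(4R,5S)-2-(benzenesulfonyl)-4-({[tert-butyl(dimethyl)silyl]oxy}methyl)-5-[3,5-dimethoxy-4-(methoxymethoxy)phenyl]oxolan-2-yl}stannane (not isolated) | CCCC[Sn](CCCC)(CCCC)C1(S(=O)(=O)c2ccccc2)C[C@H](CO[Si](C)(C)C(C)(C)C)[C@@H](c2cc(OC)c(OCOC)c(OC)c2)O1
F9 | step 8 | tributyl{(4R,5S)-4-({[tert-butyl(dimethyl)silyl]oxy}methyl)-5-[3,5-dimethoxy-4-(methoxymethoxy)phenyl]-4,5-dihydrofuran-2-yl}stannane | CCCC[Sn](CCCC)(CCCC)C1=C[C@H](CO[Si](C)(C)C(C)(C)C)[C@@H](c2cc(OC)c(OCOC)c(OC)c2)O1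
F10 | step 11 | (2S,3R)-5-formyl-2-(4-hydroxy-3,5-dimethoxyphenyl)-3-(hydroxymethyl)-7-methoxy-2,3-dihydro-1-benzofuran-4-yl trifluoromethanesulfonate | COc1cc([C@H]2Oc3c(OC)cc(C=O)c(OS(=O)(=O)C(F)(F)F)c3[C@@H]2CO)cc(OC)c1O
F11 | step 13 | tert-butyl (2E)-3-[(2S,3R)-2-(4-hydroxy-3,5-dimethoxyphenyl)-3-(hydroxymethyl)-7-methoxy-2,3-dihydro-1-benzofuran-5-yl]prop-2-enoate | COc1cc([C@H]2Oc3c(OC)cc(/C=C/C(=O)OC(C)(C)C)cc3[C@@H]2CO)cc(OC)c1O
A1 | alternative 1 | methyl (2S,3S)-5-bromo-2-[3,5-dimethoxy-4-(methylsulfonyloxy)phenyl]-7-methoxy-2,3-dihydro-1-benzofuran-3-carboxylate (trans) | COc1cc([C@H]2Oc3c(OC)cc(Br)cc3[C@@H]2C(=O)OC)cc(OC)c1OS(C)(=O)=O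
A2 | alternative 1 | (2S)-6-bromo-2-[3,5-dimethoxy-4-(methylsulfonyloxy)phenyl]-8-methoxy-2,3-dihydro-4H-chromen-4-one | COc1cc([C@@H]2CC(=O)c3cc(Br)cc(OC)c3O2)cc(OC)c1OS(C)(=O)=O
A3 | alternative 2 | tert-butyl{(2R,3S)-3-[4-(benzyloxy)-3,5-dimethoxyphenyl]-2-[2-(benzyloxy)-5-(1,3-dioxolan-2-yl)-3-methoxyphenyl]-3-(4,4,5,5-tetramethyl-1,3,2-dioxaborolan-2-yl)propoxy}dimethylsilane | COc1cc([C@@H](B2OC(C)(C)C(C)(C)O2)[C@@H](CO[Si](C)(C)C(C)(C)C)c2cc(C3OCCO3)cc(OC)c2OCc2ccccc2)cc(OC)c1OCc1ccccc1
A4 | alternative 2 | tert-butyl(dimethyl){[(2E)-3-(4,4,5,5-tetramethyl-1,3,2-dioxaborolan-2-yl)prop-2-en-1-yl]oxy}silane | CC(C)(C)[Si](C)(C)OC/C=C/B1OC(C)(C)C(C)(C)O1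
A5 | alternative 2 | 2-[4-(benzyloxy)-3-iodo-5-methoxyphenyl]-1,3-dioxolane | COc1cc(C2OCCO2)cc(I)c1OCc1ccccc1
A6 | alternative 2 | [4-(benzyloxy)-3,5-dimethoxyphenyl]lithium | [Li]c1cc(OC)c(OCc2ccccc2)c(OC)c1
A7 | alternative 3 | (2S,3R)-5-bromo-2-[3,5-dimethoxy-4-(methoxymethoxy)phenyl]-7-methoxy-3-(nitromethyl)-2,3-dihydro-1-benzofuran (trans) | COc1cc([C@H]2Oc3c(OC)cc(Br)cc3[C@@H]2C[N+](=O)[O-])cc(OC)c1OCOC
A8 | alternative 3 | 4-bromo-2-methoxy-6-[(E)-2-nitroethenyl]phenol | COc1cc(Br)cc(/C=C/[N+](=O)[O-])c1O
A9 | alternative 3 | 1-[3,5-dimethoxy-4-(methoxymethoxy)benzyl]-trans-2,5-dimethylthiolan-1-ium trifluoromethanesulfonate (thiolane stereochemistry not shown) | COCOc1c(OC)cc(C[S+]2C(C)CCC2C)cc1OC.[O-]S(=O)(=O)C(F)(F)F
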